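The cyclopentane ring of the trans-hydrindane (octahydroindene numbering) is disconnected between the carbinol carbon C1 and the ring methylene C2. The array C1–C7a–C3a–C3–C2 is a latent 4-pentenal, so rhodium-catalysed intramolecular hydroacylation of a cyclohexane carrying trans-diequatorial formyl (C1) and vinyl (C3–C2) groups forges C1–C2, closes the five-membered ring and fixes the trans ring fusion in one atom-economical operation; methyl addition then gives the C1 carbinol. The precursor is a gem-diester cyclohexane from a palladium/enamine allylation; later the axial C4 hydroxyl lactonizes one ester, and a dianion Claisen annulation with final diprenylation builds the spiro trione ring.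

Key step: step 7

Remark: ring atoms are numbered as in octahydroindene (C1 and C4 are the two carbinol carbons, C6 the quaternary carbon that becomes the spiro centre); the target is one of several rapidly interconverting enol tautomers; 1, 2 and 12 are taken as commercial.

Step 1
Reactants: 1 di-tert-butyl malonate; 2 (S)-2-methylglycidol
Product: 3 di-tert-butyl 2-[(2R)-2,3-dihydroxy-2-methylpropyl]propanedioate
Conditions: NaOt-Bu (0.2 equiv), t-BuOH, 50 °C
Reagents that add atoms: none
Why: Malonic ester alkylation by SN2 opening of the 2,2-disubstituted epoxide at its CH2 terminus should leave the carbinol stereocentre untouched, the Payne rearrangement of 2 being degenerate and the tert-butyl esters resisting lactonization by the tertiary alkoxide.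

Step 2
Reactants: 3 di-tert-butyl 2-[(2R)-2,3-dihydroxy-2-methylpropyl]propanedioate
Product: 4 di-tert-butyl 2-[(2R)-2-hydroxy-2-methyl-3-oxopropyl]propanedioate
Conditions: IBX (1.5 equiv), DMSO, 23 °C
Reagents that add atoms: none
Why: IBX oxidation should convert the primary alcohol of the 1,2-diol into the aldehyde without glycol cleavage, and the quaternary α-carbon cannot epimerize.

Step 3
Reactants: 4 di-tert-butyl 2-[(2R)-2-hydroxy-2-methyl-3-oxopropyl]propanedioate
Product: 5 di-tert-butyl 2-[(2R,3RS)-2,3-dihydroxy-2-methylpent-4-en-1-yl]propanedioate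
Conditions: CH2=CHMgBr (3.3 equiv), THF, −78 to 0 °C; aq. NH4Cl
Reagents that add atoms: vinylmagnesium bromide, C=C[Mg]Br
Why: Grignard 1,2-addition to the aldehyde follows deprotonation of the hydroxyl and the malonate C–H (the magnesium enolate shields the esters), and the new carbinol centre may form as both epimers because it is ionized in step 6.

Step 4
Reactants: 5 di-tert-butyl 2-[(2R,3RS)-2,3-dihydroxy-2-methylpent-4-en-1-yl]propanedioate
Product: 6 di-tert-butyl 2-[(2R,3RS)-2,3-dihydroxy-2-methylpent-4-en-1-yl]-2-(3-oxopropyl)propanedioate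
Conditions: acrolein (1.3 equiv), DBU (0.1 equiv), MeCN, 0 °C
Reagents that add atoms: acrolein, C=CC=O
Why: Base-catalysed Michael addition of the malonate C–H to acrolein should create the quaternary carbon, which is not stereogenic while its two esters are identical.

Step 5
Reactants: 6 di-tert-butyl 2-[(2R,3RS)-2,3-dihydroxy-2-methylpent-4-en-1-yl]-2-(3-oxopropyl)propanedioate
Product: 7 di-tert-butyl 2-{(2R,3RS)-2-hydroxy-3-[(methoxycarbonyl)oxy]-2-methylpent-4-en-1-yl}-2-(3-oxopropyl)propanedioate
Conditions: ClCO2Me (1.5 equiv), pyridine, CH2Cl2, 0 °C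
Reagents that add atoms: methyl chloroformate, COC(=O)Cl
Why: Acylation by the chloroformate should take place at the secondary allylic alcohol and not at the hindered tertiary one, which turns it into the leaving group for π-allyl formation.

Step 6
Reactants: 7 di-tert-butyl 2-{(2R,3RS)-2-hydroxy-3-[(methoxycarbonyl)oxy]-2-methylpent-4-en-1-yl}-2-(3-oxopropyl)propanedioate
Product: 8 di-tert-butyl (3R,4S,5R)-4-ethenyl-5-formyl-3-hydroxy-3-methylcyclohexane-1,1-dicarboxylate
Conditions: Pd(PPh3)4 (5 mol %), pyrrolidine (0.3 equiv), THF, 23 °C
Reagents that add atoms: none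
Why: In this Tsuji–Trost allylation of an aldehyde under combined zerovalent palladium and enamine catalysis the π-allylpalladium complex from the carbonate should be attacked at its proximal terminus (6-exo) by the pyrrolidine enamine through a chair with the C3 hydroxyl axial (no methyl/axial-ester clash) and the allyl unit equatorial, which sets C4 from the glycidol-derived centre, while the formyl-bearing C5 equilibrates through the enamine to the equatorial trans epimer.

Step 7
Reactants: 8 di-tert-butyl (3R,4S,5R)-4-ethenyl-5-formyl-3-hydroxy-3-methylcyclohexane-1,1-dicarboxylate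
Product: 9 di-tert-butyl (3aS,4R,7aR)-4-hydroxy-4-methyl-1-oxo-octahydroindene-6,6-dicarboxylate (trans-fused)
Conditions: [Rh(nbd)(dppe)]BF4 (5 mol %, activated with H2, then Ar), CH2Cl2, 23 °C
Reagents that add atoms: none
Why: Monovalent rhodium inserts into the formyl C–H bond to give an acyl rhodium hydride (trivalent rhodium), the vinyl group inserts into Rh–H with hydride delivery to its internal carbon, and reductive elimination from the six-membered acyl–alkyl rhodacycle joins the acyl carbon (C1) to the former terminal vinyl carbon (C2). The closest known reaction type is the rhodium-catalysed intramolecular hydroacylation of 4-pentenals to cyclopentanones with cationic bisphosphine catalysts. The cyclopentanone ring closes in a formally 5-endo-trig sense with respect to the alkene, which the metallacycle pathway allows where radical or ionic closures would fail. No new stereocentre is formed: the trans ring fusion is inherited from the trans-diequatorial formyl and vinyl groups of 8 and should persist because the neutral conditions do not enolize C7a. The step needs chemoselectivity over decarbonylation and alkene isomerization, which the cationic dppe complex at room temperature and the fixed gauche arrangement of the two reacting groups on the chair should secure; the tertiary alcohol and the tert-butyl esters are spectators.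

Step 8
Reactants: 9 di-tert-butyl (3aS,4R,7aR)-4-hydroxy-4-methyl-1-oxo-octahydroindene-6,6-dicarboxylate
Product: 10 di-tert-butyl (1S,3aS,4R,7aR)-1,4-dihydroxy-1,4-dimethyl-octahydroindene-6,6-dicarboxylate
Conditions: MeMgBr (3 equiv), CeCl3 (3 equiv), THF, −78 °C
Reagents that add atoms: methylmagnesium bromide, C[Mg]Br
Why: Non-enolizing organocerium 1,2-addition (so C7a is not epimerized to the cis-hydrindanone) should occur on the α-face, trans to the ring bond C7a–C7 as with 2-alkylcyclopentanones, which places the new methyl α and the hydroxyl β, while the tert-butyl esters stay inert.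

Step 9
Reactants: 10 di-tert-butyl (1S,3aS,4R,7aR)-1,4-dihydroxy-1,4-dimethyl-octahydroindene-6,6-dicarboxylate
Product: 11 tert-butyl ester γ-lactone (6-oxabicyclo[3.2.1]octan-7-one bridge between the C4 oxygen and the cis C6 carboxyl)
Conditions: KOt-Bu (0.2 equiv), THF, 50 °C
Reagents that add atoms: none
Why: The alkoxide of the axial C4 hydroxyl should transesterify the only ester it can reach, the cis (axial) one in a 1,3-diaxial relationship, so that this lactonization desymmetrizes the gem-diester and defines the configuration of the future spiro carbon.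

Step 10
Reactants: 11 tert-butyl ester γ-lactone; 12 6-methylheptane-2,4-dione
Product: 15 spiro acyl triketone lacking the prenyl groups, via dilithium dianion 13 (not isolated), via triketone 14 (not isolated)
Conditions: 12 (3 equiv), LiN(i-Pr)2 (6 equiv), THF, −78 to 0 °C; then 11, 0 to 23 °C; then 60 °C; aq. HCl
Reagents that add atoms: none
Why: Acylation of the β-diketone dianion at its terminal carbon by the strained lactone (not by the hindered tert-butyl ester) and Claisen closure of the central carbon onto that ester in a Dieckmann-type 6-exo-trig step should build the cyclic β-triketone with the lactone-derived carbonyl next to the ring CH2 and the ester-derived carbonyl next to the acylated carbon, which fixes the spiro configuration.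

Step 11
Reactants: 15 spiro acyl triketone lacking the prenyl groups
Product: 17 CNP0198642.4, via monoprenyl triketone 16 (not isolated)
Conditions: prenyl bromide (2.3 equiv), NaOMe (3.5 equiv), MeOH, 0 to 23 °C
Reagents that add atoms: prenyl bromide, CC(C)=CCBr
Why: Twofold C-alkylation of the ring CH2 flanked by two carbonyls under protic basic conditions (the gem-diprenylation known from the lupulone series) should give the target, the acyl-bearing carbon and the two tertiary alcohols being unreactive.

Compound list
1 | di-tert-butyl propanedioate (di-tert-butyl malonate) | CC(C)(C)OC(=O)CC(=O)OC(C)(C)C | starting material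
2 | [(2S)-2-methyloxiran-2-yl]methanol ((S)-2-methylglycidol) | OC[C@@]1(C)CO1 | starting material
3 | di-tert-butyl 2-[(2R)-2,3-dihydroxy-2-methylpropyl]propanedioate | CC(C)(C)OC(=O)C(C(=O)OC(C)(C)C)C[C@@](C)(O)CO | intermediate
4 | di-tert-butyl 2-[(2R)-2-hydroxy-2-methyl-3-oxopropyl]propanedioate | CC(C)(C)OC(=O)C(C(=O)OC(C)(C)C)C[C@@](C)(O)C=O | intermediate
5 | di-tert-butyl 2-[(2R,3RS)-2,3-dihydroxy-2-methylpent-4-en-1-yl]propanedioate (both carbinol epimers) | CC(C)(C)OC(=O)C(C(=O)OC(C)(C)C)C[C@@](C)(O)C(O)C=C | intermediate
6 | di-tert-butyl 2-[(2R,3RS)-2,3-dihydroxy-2-methylpent-4-en-1-yl]-2-(3-oxopropyl)propanedioate | CC(C)(C)OC(=O)C(CCC=O)(C(=O)OC(C)(C)C)C[C@@](C)(O)C(O)C=C | intermediate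
7 | di-tert-butyl 2-{(2R,3RS)-2-hydroxy-3-[(methoxycarbonyl)oxy]-2-methylpent-4-en-1-yl}-2-(3-oxopropyl)propanedioate | CC(C)(C)OC(=O)C(CCC=O)(C(=O)OC(C)(C)C)C[C@@](C)(O)C(OC(=O)OC)C=C | intermediate
8 | di-tert-butyl (3R,4S,5R)-4-ethenyl-5-formyl-3-hydroxy-3-methylcyclohexane-1,1-dicarboxylate (OH axial, vinyl and formyl equatorial and trans) | CC(C)(C)OC(=O)C1(C(=O)OC(C)(C)C)C[C@@H](C=O)[C@H](C=C)[C@](C)(O)C1 | intermediate
9 | di-tert-butyl (3aS,4R,7aR)-4-hydroxy-4-methyl-1-oxo-octahydroindene-6,6-dicarboxylate (trans-fused) | CC(C)(C)OC(=O)C1(C(=O)OC(C)(C)C)C[C@@H]2[C@H](CCC2=O)[C@](C)(O)C1 | intermediate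
10 | di-tert-butyl (1S,3aS,4R,7aR)-1,4-dihydroxy-1,4-dimethyl-octahydroindene-6,6-dicarboxylate | CC(C)(C)OC(=O)C1(C(=O)OC(C)(C)C)C[C@@H]2[C@H](CC[C@]2(C)O)[C@](C)(O)C1 | intermediate
11 | γ-lactone of 10 between the C4 oxygen and the cis C6 carboxyl; the trans C6 carboxyl remains a tert-butyl ester; C1 hydroxyl free; ring configurations as in 10 | CC(C)(C)OC(=O)[C@@]12C[C@@H]3[C@H](CC[C@]3(C)O)[C@@](C)(C1)OC2=O | intermediate
12 | 6-methylheptane-2,4-dione | CC(C)CC(=O)CC(C)=O | starting material
13 | dilithium dianion of 12 (terminal methyl and central carbon; not isolated) | [Li+].[Li+].C=C([O-])C=C([O-])CC(C)C | intermediate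
14 | tert-butyl (1S,3aS,4R,6S,7aR)-1,4-dihydroxy-1,4-dimethyl-6-(7-methyl-3,5-dioxooctanoyl)-octahydroindene-6-carboxylate (not isolated) | CC(C)CC(=O)CC(=O)CC(=O)[C@]1(C(=O)OC(C)(C)C)C[C@@H]2[C@H](CC[C@]2(C)O)[C@](C)(O)C1 | intermediate
15 | 3-hydroxy-2-(3-methylbutanoyl)cyclohex-2-ene-1,5-dione spiro-linked through its C6 (S) to C6 of (1S,3aS,4R,7aR)-1,4-dihydroxy-1,4-dimethyl-octahydroindene; the C5 carbonyl (next to the ring CH2) is cis to the C4 hydroxyl | CC(C)CC(=O)C1=C(O)CC(=O)[C@@]2(C[C@@H]3[C@H](CC[C@]3(C)O)[C@](C)(O)C2)C1=O | intermediate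
16 | 4-monoprenyl derivative of 15 (epimers and enol tautomers at C4 of the triketone ring; not isolated) | CC(C)CC(=O)C1=C(O)C(CC=C(C)C)C(=O)[C@@]2(C[C@@H]3[C@H](CC[C@]3(C)O)[C@](C)(O)C2)C1=O | intermediate
17 | CNP0198642.4: 3-hydroxy-2-(3-methylbutanoyl)-4,4-bis(3-methylbut-2-en-1-yl)cyclohex-2-ene-1,5-dione spiro-linked through its C6 (S) to C6 of (1S,3aS,4R,7aR)-1,4-dihydroxy-1,4-dimethyl-octahydroindene | CC(C)=CCC1(CC=C(C)C)C(=O)[C@@]2(C[C@@H]3[C@H](CC[C@]3(C)O)[C@](C)(O)C2)C(=O)C(C(=O)CC(C)C)=C1O | target

Total step count: 11. Longest linear sequence: 11 steps (from 1 to 17).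

Steps most likely to fail

Step 6. N-allylation of the amine catalyst or attack of methoxide at the unhindered allyl terminus may outrun attack of the enamine at the hindered terminus next to the quaternary carbinol carbon, and facial control at C4 may be insufficient. The fallback sets out from 4 and returns at 8.
- Michael addition of 4 to acrylonitrile (DBU cat.) should give di-tert-butyl 2-(2-cyanoethyl)-2-[(2R)-2-hydroxy-2-methyl-3-oxopropyl]propanedioate F1.
- KOt-Bu in t-BuOH should close the six-membered ring by addition of the nitrile α-carbanion to the non-enolizable aldehyde and dehydration, giving the γ-hydroxy alkenenitrile di-tert-butyl (5R)-3-cyano-5-hydroxy-5-methylcyclohex-3-ene-1,1-dicarboxylate F2.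
- Deprotonation of the hydroxyl with t-BuMgCl and chelation-controlled conjugate addition of CH2=CHMgBr should deliver the vinyl group to C4 on the face of the hydroxyl, giving di-tert-butyl (3R,4S,5RS)-5-cyano-4-ethenyl-3-hydroxy-3-methylcyclohexane-1,1-dicarboxylate F3.
- i-Bu2AlH at −78 °C, hydrolysis of the imine and equilibration of the formyl centre with a trace of base should give 8.

Step 10. Claisen closure onto the hindered tert-butyl ester may be slow, O-acylation to a pyranone may compete, and the diketone may be deprotonated on its isobutyl side. The fallback sets out from 11 and returns at 15, with the order of the two acylations reversed.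
- Me3SiOTf/2,6-lutidine should cleave the tert-butyl ester and cap the C1 hydroxyl; aqueous work-up gives the lactone acid with a C1 trimethylsilyl ether F4.
- (COCl)2 with catalytic DMF should give the acid chloride F5.
- C-acylation of the magnesium enolate of 12 (MgCl2, Et3N) at its central carbon should give the triacylmethane F6.
- LiN(i-Pr)2 (3 equiv) should generate the acetyl methyl carbanion, which closes onto the lactone carbonyl in a 6-exo-trig Claisen step; acidic work-up removes the silyl ether and gives 15.

Step 8. Facial selectivity of the methyl addition may be low or reversed (torsional control favours β-attack), and enolization may epimerize the ring fusion. The fallback sets out from 9 and returns at 10.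
- Non-basic methylenation (Zn, CH2Br2, TiCl4) should give the exocyclic alkene di-tert-butyl (3aS,4R,7aR)-4-hydroxy-4-methyl-1-methylidene-octahydroindene-6,6-dicarboxylate F7.
- Mukaiyama hydration (Mn(dpm)3, dpm = dipivaloylmethanato, PhSiH3, O2, i-PrOH; then PPh3) installs the hydroxyl at the tertiary carbon from the face that a carbon nucleophile prefers, which is the complementary stereochemical outcome, and should give 10.

Further compounds
F1 | step 6 | di-tert-butyl 2-(2-cyanoethyl)-2-[(2R)-2-hydroxy-2-methyl-3-oxopropyl]propanedioate | CC(C)(C)OC(=O)C(CCC#N)(C(=O)OC(C)(C)C)C[C@@](C)(O)C=O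
F2 | step 6 | di-tert-butyl (5R)-3-cyano-5-hydroxy-5-methylcyclohex-3-ene-1,1-dicarboxylate | CC(C)(C)OC(=O)C1(C(=O)OC(C)(C)C)CC(C#N)=C[C@](C)(O)C1
F3 | step 6 | di-tert-butyl (3R,4S,5RS)-5-cyano-4-ethenyl-3-hydroxy-3-methylcyclohexane-1,1-dicarboxylate | CC(C)(C)OC(=O)C1(C(=O)OC(C)(C)C)CC(C#N)[C@H](C=C)[C@](C)(O)C1
F4 | step 10 | lactone carboxylic acid from 11 with the C1 hydroxyl as trimethylsilyl ether | O=C(O)[C@@]12C[C@@H]3[C@H](CC[C@]3(C)O[Si](C)(C)C)[C@@](C)(C1)OC2=O
F5 | step 10 | acid chloride of F4 | O=C(Cl)[C@@]12C[C@@H]3[C@H](CC[C@]3(C)O[Si](C)(C)C)[C@@](C)(C1)OC2=O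
F6 | step 10 | triacylmethane from F5 and 12 (central carbon of 12 acylated) | CC(=O)C(C(=O)CC(C)C)C(=O)[C@@]12C[C@@H]3[C@H](CC[C@]3(C)O[Si](C)(C)C)[C@@](C)(C1)OC2=O
F7 | step 8 | di-tert-butyl (3aS,4R,7aR)-4-hydroxy-4-methyl-1-methylidene-octahydroindene-6,6-dicarboxylate | CC(C)(C)OC(=O)C1(C(=O)OC(C)(C)C)C[C@@H]2[C@H](CCC2=C)[C@](C)(O)C1
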